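**Retrosynthetic overview**

1. The C50 polyene is cut at C7=C8 and C7'=C8' (two Julia–Kocienski olefinations) into all-E crocetindialdehyde and two C15 ring sulfones. Ring A is the prenyl ring (C1–C6), ring B the hydroxybutenyl ring (C1'–C6'); its CH2OH is carried as a methyl ester and released last.
2. Both sulfones come from one cyclohexenone: the side chains are made by cross-metathesis of a C2-allyl group, and C6, α to the ring ketone, is epimerised by base, so that the same ketone supplies the 2,6-cis ring A and the 2',6'-trans ring B.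
3. The six-membered ring is made first, in the key step: an amine-catalysed Michael addition/aldol condensation ([4+2] annulation) of pent-4-enal with ethyl 2-isopropylideneacetoacetate, which forms C1'–C2' and C3'–C4' in one operation.
4. Enabling feature: in ring B the quaternary gem-dimethyl carbon C1' is not stereogenic and lies β to C5', and the C4'=C5'(CH3) double bond is a masked C5' ketone. C1' can therefore be the β-carbon of an isopropylidene β-keto ester (its ester is C7'), C3'–C4' an aldol condensation, and C2' the only stereocentre to control.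
5. Order of events: carbocycle of rings A and B (one annulation) → C7 thioether and C6 epimerisation (divergence) → side chains → polyene assembly, ring A end first.

Key step: step 2

Remark on the chemistry: the SMILES fixes ring A as (2S,6R), 2,6-cis, and ring B as (2'R,6'S), 2',6'-trans, with the same spatial sense at C2 and C2'; the route is built for this pattern (carotenoid numbering: C1 = CMe2, C2 = CH with the C5 side chain, C5 = C–CH3, C6 = CH with the polyene).
Assumption: pent-4-enal, all-E crocetindialdehyde and (S)-2-[diphenyl(trimethylsilyloxy)methyl]pyrrolidine are bought.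

**Route**

Step 1
Reactants: 1 acetone; 2 ethyl acetoacetate
Product: 3 ethyl 2-acetyl-3-methylbut-2-enoate
Conditions: ZnCl2 (10 mol %), Ac2O, 50 °C
Reagents that add atoms: none
Why: Knoevenagel condensation of the active methylene compound with acetone, with acetic anhydride taking up the water; no stereocentre is formed.

Step 2
Reactants: 3 ethyl 2-acetyl-3-methylbut-2-enoate; 4 pent-4-enal
Product: 6 ethyl (5S)-6,6-dimethyl-2-oxo-5-(prop-2-en-1-yl)cyclohex-3-ene-1-carboxylate, via keto aldehyde 5 (not isolated)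
Conditions: (S)-2-[diphenyl(trimethylsilyloxy)methyl]pyrrolidine (20 mol %), PhCO2H (20 mol %), toluene, 23 °C, slow addition of 4; then TsOH·H2O (0.5 equiv), 50 °C
Reagents that add atoms: none
Why: Proposed new method: the amine and 4 form an (E)-enamine whose C2' adds to the β-carbon C1' of the doubly activated alkylidene acetoacetate 3 (C1'–C2' bond), and after hydrolysis the acetyl methyl carbon C4' of 5 attacks the aldehyde carbon C3' (C3'–C4' bond) in an acid-promoted aldol addition followed by dehydration; the closest known reactions are amine-catalysed Michael additions of aldehydes to alkylidene malonates and the amine-catalysed Michael/aldol-condensation route from β-keto esters and enals to 2-oxocyclohex-3-ene-1-carboxylates, which passes through the same kind of 1,5-keto aldehyde, whereas a β,β-dimethyl acceptor has not been shown. The ring closes in the 6-(enolendo)-exo-trig mode. The only lasting new stereocentre, C2', is set by the catalyst: the diphenyl(trimethylsilyloxy)methyl group blocks one face of the s-trans enamine, so 3 adds to the open face, which by analogy with nitroalkene acceptors should give the (R)-aldehyde 5 from the (S)-amine; C1' carries two methyl groups and is not stereogenic, and C6' is an epimerisable β-keto ester carbon that is left uncontrolled on purpose. The step needs cross-addition to win over self-aldol of 4 (two acceptor groups on 3, slow addition of 4), closure at C4' and not C6' (C6' would give a four-membered ring), and retention at C2' during dehydration (C2' is shielded by the neighbouring quaternary carbon, and the aldehyde rests as the cyclic hemiacetal of the β-keto ester enol until it cyclises).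

Step 3
Reactants: 6 ethyl (5S)-6,6-dimethyl-2-oxo-5-(prop-2-en-1-yl)cyclohex-3-ene-1-carboxylate
Product: 7 (4S)-6-(hydroxymethyl)-5,5-dimethyl-4-(prop-2-en-1-yl)cyclohex-2-en-1-ol (diastereomers at C1 and C6)
Conditions: i-Bu2AlH (5 equiv), CH2Cl2, −78 → 0 °C; aqueous potassium sodium tartrate
Reagents that add atoms: none
Why: Aluminium hydride reduction (1,2-addition to the enone carbonyl, full reduction of the ester) should give the diol; the carbinol centre made here is erased in step 4.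

Step 4
Reactants: 7 (4S)-6-(hydroxymethyl)-5,5-dimethyl-4-(prop-2-en-1-yl)cyclohex-2-en-1-ol
Product: 8 (4S)-6-(hydroxymethyl)-5,5-dimethyl-4-(prop-2-en-1-yl)cyclohex-2-en-1-one (C6 epimers)
Conditions: MnO2 (15 equiv), CH2Cl2, 23 °C
Reagents that add atoms: none
Why: Chemoselective allylic oxidation with MnO2 restores the enone and leaves the saturated primary alcohol untouched.

Step 5
Reactants: 8 (4S)-6-(hydroxymethyl)-5,5-dimethyl-4-(prop-2-en-1-yl)cyclohex-2-en-1-one
Product: 9 (4S,6S)-5,5-dimethyl-6-{[(1-phenyl-1H-tetrazol-5-yl)sulfanyl]methyl}-4-(prop-2-en-1-yl)cyclohex-2-en-1-one (2,6-cis in carotenoid numbering)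
Conditions: 1-phenyl-1H-tetrazole-5-thiol (1.2 equiv), PPh3, diisopropyl azodicarboxylate, THF, 0 → 23 °C; chromatography
Reagents that add atoms: 1-phenyl-1H-tetrazole-5-thiol, Sc1nnnn1-c1ccccc1
Why: Mitsunobu thioetherification of the primary alcohol (an elimination/thia-Michael path through the α-methylene ketone would end at the same sulfide); C6 is α to the ketone and is not controlled here, so the cis epimer 9 is isolated by chromatography and assigned by the NOE between the ring hydrogens at C4 and C6, while the trans epimer that forms beside it is pooled with the product of step 6.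

Step 6
Reactants: 9 (4S,6S)-5,5-dimethyl-6-{[(1-phenyl-1H-tetrazol-5-yl)sulfanyl]methyl}-4-(prop-2-en-1-yl)cyclohex-2-en-1-one
Product: 10 (4S,6R)-5,5-dimethyl-6-{[(1-phenyl-1H-tetrazol-5-yl)sulfanyl]methyl}-4-(prop-2-en-1-yl)cyclohex-2-en-1-one (2,6-trans in carotenoid numbering)
Conditions: 1,8-diazabicyclo[5.4.0]undec-7-ene (10 mol %), CH2Cl2, 0 → 23 °C, to constant epimer ratio; chromatography, recovered 9 re-submitted
Reagents that add atoms: none
Why: Base-catalysed epimerisation of the ketone α-carbon C6, through the enolate or through reversible β-elimination and thia-Michael re-addition of the tetrazolethiolate, should give an equilibrium mixture of the two epimers (expected to be close in energy, because the gem-dimethyl carbon between C4 and C6 levels the axial/equatorial preference) from which 10 is separated, while the tertiary γ-hydrogen at C4 next to the quaternary carbon should exchange far more slowly than the doubly activated α'-hydrogen.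

Step 7
Reactants: 10 (4S,6R)-5,5-dimethyl-6-{[(1-phenyl-1H-tetrazol-5-yl)sulfanyl]methyl}-4-(prop-2-en-1-yl)cyclohex-2-en-1-one
Product: 12 (4S,6R)-5,5-dimethyl-6-{[(1-phenyl-1H-tetrazol-5-yl)sulfanyl]methyl}-4-(prop-2-en-1-yl)cyclohex-1-en-1-yl trifluoromethanesulfonate, via lithium enolate 11 (not isolated)
Conditions: Li[HB(s-Bu)3] (1.1 equiv), THF, −78 °C; then PhNTf2 (1.3 equiv), −78 → 0 °C
Reagents that add atoms: N-phenylbis(trifluoromethanesulfonimide), O=S(=O)(N(c1ccccc1)S(=O)(=O)C(F)(F)F)C(F)(F)F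
Why: Conjugate (1,4-) hydride reduction of the β-unsubstituted cyclohexenone by the bulky borohydride gives the C4'–C5' enolate regiospecifically (C3' becomes CH2), and O-triflation fixes the double bond there without touching C6'.

Step 8
Reactants: 12 (4S,6R)-5,5-dimethyl-6-{[(1-phenyl-1H-tetrazol-5-yl)sulfanyl]methyl}-4-(prop-2-en-1-yl)cyclohex-1-en-1-yl trifluoromethanesulfonate
Product: 13 1-phenyl-5-({[(1S,5S)-2,6,6-trimethyl-5-(prop-2-en-1-yl)cyclohex-2-en-1-yl]methyl}sulfanyl)-1H-tetrazole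
Conditions: MeZnCl (2.5 equiv), Pd(PPh3)4 (5 mol %), THF, 50 °C
Reagents that add atoms: methylzinc chloride, C[Zn]Cl
Why: Negishi cross-coupling of the alkenyl triflate installs the C5' methyl group with the C4'=C5' double bond kept in place, oxidative addition to the triflate being expected to outpace any insertion into the heteroaryl C–S bond.

Step 9
Reactants: 13 1-phenyl-5-({[(1S,5S)-2,6,6-trimethyl-5-(prop-2-en-1-yl)cyclohex-2-en-1-yl]methyl}sulfanyl)-1H-tetrazole
Product: 14 1-phenyl-5-({[(1S,5S)-2,6,6-trimethyl-5-(prop-2-en-1-yl)cyclohex-2-en-1-yl]methyl}sulfonyl)-1H-tetrazole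
Conditions: (NH4)6Mo7O24·4H2O (10 mol %), 30% aqueous H2O2 (5 equiv), EtOH, 0 → 23 °C
Reagents that add atoms: hydrogen peroxide, OO
Why: Molybdate-catalysed sulfide-to-sulfone oxidation should be selective for sulfur, since no allylic alcohol is present to direct epoxidation of the olefins.

Step 10
Reactants: 14 1-phenyl-5-({[(1S,5S)-2,6,6-trimethyl-5-(prop-2-en-1-yl)cyclohex-2-en-1-yl]methyl}sulfonyl)-1H-tetrazole
Product: 15 methyl (2E)-2-methyl-4-[(1R,5S)-4,6,6-trimethyl-5-{[(1-phenyl-1H-tetrazol-5-yl)sulfonyl]methyl}cyclohex-3-en-1-yl]but-2-enoate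
Conditions: methyl methacrylate (10 equiv), second-generation Grubbs catalyst (5 mol %), CH2Cl2, 40 °C
Reagents that add atoms: methyl methacrylate, C=C(C)C(=O)OC
Why: Olefin cross-metathesis of the terminal allyl group with the 1,1-disubstituted acrylate should give the trisubstituted enoate with the thermodynamically favoured (E) geometry, the trisubstituted ring olefin being inert.

Step 11
Reactants: 9 (4S,6S)-5,5-dimethyl-6-{[(1-phenyl-1H-tetrazol-5-yl)sulfanyl]methyl}-4-(prop-2-en-1-yl)cyclohex-2-en-1-one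
Product: 17 (4S,6S)-5,5-dimethyl-6-{[(1-phenyl-1H-tetrazol-5-yl)sulfanyl]methyl}-4-(prop-2-en-1-yl)cyclohex-1-en-1-yl trifluoromethanesulfonate, via lithium enolate 16 (not isolated)
Conditions: Li[HB(s-Bu)3] (1.1 equiv), THF, −78 °C; then PhNTf2 (1.3 equiv), −78 → 0 °C
Reagents that add atoms: N-phenylbis(trifluoromethanesulfonimide), O=S(=O)(N(c1ccccc1)S(=O)(=O)C(F)(F)F)C(F)(F)F
Why: Same conjugate reduction/enolate triflation as in step 7, regiospecific for the C4=C5 position and without effect on the cis C6 centre.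

Step 12
Reactants: 17 (4S,6S)-5,5-dimethyl-6-{[(1-phenyl-1H-tetrazol-5-yl)sulfanyl]methyl}-4-(prop-2-en-1-yl)cyclohex-1-en-1-yl trifluoromethanesulfonate
Product: 18 1-phenyl-5-({[(1R,5S)-2,6,6-trimethyl-5-(prop-2-en-1-yl)cyclohex-2-en-1-yl]methyl}sulfanyl)-1H-tetrazole
Conditions: MeZnCl (2.5 equiv), Pd(PPh3)4 (5 mol %), THF, 50 °C
Reagents that add atoms: methylzinc chloride, C[Zn]Cl
Why: Negishi cross-coupling of the alkenyl triflate, as in step 8.

Step 13
Reactants: 18 1-phenyl-5-({[(1R,5S)-2,6,6-trimethyl-5-(prop-2-en-1-yl)cyclohex-2-en-1-yl]methyl}sulfanyl)-1H-tetrazole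
Product: 19 1-phenyl-5-({[(1R,5S)-2,6,6-trimethyl-5-(prop-2-en-1-yl)cyclohex-2-en-1-yl]methyl}sulfonyl)-1H-tetrazole
Conditions: (NH4)6Mo7O24·4H2O (10 mol %), 30% aqueous H2O2 (5 equiv), EtOH, 0 → 23 °C
Reagents that add atoms: hydrogen peroxide, OO
Why: Molybdate-catalysed sulfide-to-sulfone oxidation, done before the electron-rich prenyl olefin is installed.

Step 14
Reactants: 19 1-phenyl-5-({[(1R,5S)-2,6,6-trimethyl-5-(prop-2-en-1-yl)cyclohex-2-en-1-yl]methyl}sulfonyl)-1H-tetrazole
Product: 20 1-phenyl-5-({[(1R,5S)-2,6,6-trimethyl-5-(3-methylbut-2-en-1-yl)cyclohex-2-en-1-yl]methyl}sulfonyl)-1H-tetrazole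
Conditions: 2-methylbut-2-ene (solvent), second-generation Grubbs catalyst (5 mol %), 40 °C, sealed tube
Reagents that add atoms: 2-methylbut-2-ene, CC=C(C)C
Why: Olefin cross-metathesis with 2-methylbut-2-ene converts the allyl group into the prenyl group (no new stereo element), the ring olefin being inert.

Step 15
Reactants: 20 1-phenyl-5-({[(1R,5S)-2,6,6-trimethyl-5-(3-methylbut-2-en-1-yl)cyclohex-2-en-1-yl]methyl}sulfonyl)-1H-tetrazole; 21 all-E crocetindialdehyde (3 equiv)
Product: 22 (2S,6R)-2-(3-methylbut-2-en-1-yl)-8'-apo-ε-caroten-8'-al (all-E)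
Conditions: KN(SiMe3)2 (1.1 equiv) added to 20 + 21, THF/DMF, −60 → 0 °C
Reagents that add atoms: none
Why: Julia–Kocienski olefination forms C7=C8, the potassium base in a polar medium favouring the (E) olefin and the excess of dialdehyde (recovered) favouring mono-olefination, while C6 is not acidified by the sulfonyl anion and should keep its configuration.

Step 16
Reactants: 22 (2S,6R)-2-(3-methylbut-2-en-1-yl)-8'-apo-ε-caroten-8'-al; 15 methyl (2E)-2-methyl-4-[(1R,5S)-4,6,6-trimethyl-5-{[(1-phenyl-1H-tetrazol-5-yl)sulfonyl]methyl}cyclohex-3-en-1-yl]but-2-enoate (1.2 equiv)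
Product: 23 (2S,6R,2'R,6'S)-2'-[(2E)-4-methoxy-3-methyl-4-oxobut-2-en-1-yl]-2-(3-methylbut-2-en-1-yl)-ε,ε-carotene (all-E)
Conditions: KN(SiMe3)2 (1.2 equiv) added to 22 + 15, THF/DMF, −60 → 0 °C; then I2 (1 mol %), CH2Cl2/hexane, daylight, 23 °C
Reagents that add atoms: none
Why: Second Julia–Kocienski olefination forms C7'=C8', and the iodine-catalysed equilibration, standard for carotenoids, should bring any (Z) isomers at C7=C8 or C7'=C8' to the all-E polyene without touching the ring stereocentres.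

Step 17
Reactants: 23 (2S,6R,2'R,6'S)-2'-[(2E)-4-methoxy-3-methyl-4-oxobut-2-en-1-yl]-2-(3-methylbut-2-en-1-yl)-ε,ε-carotene
Product: 24 (2S,6R,2'R,6'S)-2'-[(2E)-4-hydroxy-3-methylbut-2-en-1-yl]-2-(3-methylbut-2-en-1-yl)-ε,ε-carotene (target)
Conditions: i-Bu2AlH (3 equiv), CH2Cl2, −78 °C; aqueous potassium sodium tartrate
Reagents that add atoms: none
Why: 1,2-Reduction of the α,β-unsaturated ester by the aluminium hydride gives the (E)-allylic alcohol and leaves the polyene and the other olefins alone.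

**Compound list**

1 | acetone | CC(C)=O | starting material
2 | ethyl acetoacetate | CCOC(=O)CC(C)=O | starting material
3 | ethyl 2-acetyl-3-methylbut-2-enoate | CCOC(=O)C(C(C)=O)=C(C)C | intermediate
4 | pent-4-enal | C=CCCC=O | starting material
5 | ethyl (4R)-2-acetyl-4-formyl-3,3-dimethylhept-6-enoate (C2 epimers; not isolated) | CCOC(=O)C(C(C)=O)C(C)(C)[C@@H](CC=C)C=O | intermediate
6 | ethyl (5S)-6,6-dimethyl-2-oxo-5-(prop-2-en-1-yl)cyclohex-3-ene-1-carboxylate (C1 epimers) | CCOC(=O)C1C(=O)C=C[C@H](CC=C)C1(C)C | intermediate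
7 | (4S)-6-(hydroxymethyl)-5,5-dimethyl-4-(prop-2-en-1-yl)cyclohex-2-en-1-ol (diastereomers at C1 and C6) | OCC1C(O)C=C[C@H](CC=C)C1(C)C | intermediate
8 | (4S)-6-(hydroxymethyl)-5,5-dimethyl-4-(prop-2-en-1-yl)cyclohex-2-en-1-one (C6 epimers) | OCC1C(=O)C=C[C@H](CC=C)C1(C)C | intermediate
9 | (4S,6S)-5,5-dimethyl-6-{[(1-phenyl-1H-tetrazol-5-yl)sulfanyl]methyl}-4-(prop-2-en-1-yl)cyclohex-2-en-1-one | C(Sc1nnnn1-c1ccccc1)[C@@H]1C(=O)C=C[C@H](CC=C)C1(C)C | intermediate
10 | (4S,6R)-5,5-dimethyl-6-{[(1-phenyl-1H-tetrazol-5-yl)sulfanyl]methyl}-4-(prop-2-en-1-yl)cyclohex-2-en-1-one | C(Sc1nnnn1-c1ccccc1)[C@H]1C(=O)C=C[C@H](CC=C)C1(C)C | intermediate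
11 | lithium (4S,6R)-5,5-dimethyl-6-{[(1-phenyl-1H-tetrazol-5-yl)sulfanyl]methyl}-4-(prop-2-en-1-yl)cyclohex-1-en-1-olate (not isolated) | [Li+].C(Sc1nnnn1-c1ccccc1)[C@H]1C([O-])=CC[C@H](CC=C)C1(C)C | intermediate
12 | (4S,6R)-5,5-dimethyl-6-{[(1-phenyl-1H-tetrazol-5-yl)sulfanyl]methyl}-4-(prop-2-en-1-yl)cyclohex-1-en-1-yl trifluoromethanesulfonate | C(Sc1nnnn1-c1ccccc1)[C@H]1C(OS(=O)(=O)C(F)(F)F)=CC[C@H](CC=C)C1(C)C | intermediate
13 | 1-phenyl-5-({[(1S,5S)-2,6,6-trimethyl-5-(prop-2-en-1-yl)cyclohex-2-en-1-yl]methyl}sulfanyl)-1H-tetrazole | C(Sc1nnnn1-c1ccccc1)[C@H]1C(C)=CC[C@H](CC=C)C1(C)C | intermediate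
14 | 1-phenyl-5-({[(1S,5S)-2,6,6-trimethyl-5-(prop-2-en-1-yl)cyclohex-2-en-1-yl]methyl}sulfonyl)-1H-tetrazole | O=S(=O)(C[C@H]1C(C)=CC[C@H](CC=C)C1(C)C)c1nnnn1-c1ccccc1 | intermediate
15 | methyl (2E)-2-methyl-4-[(1R,5S)-4,6,6-trimethyl-5-{[(1-phenyl-1H-tetrazol-5-yl)sulfonyl]methyl}cyclohex-3-en-1-yl]but-2-enoate | O=S(=O)(C[C@H]1C(C)=CC[C@H](C/C=C(\C)C(=O)OC)C1(C)C)c1nnnn1-c1ccccc1 | intermediate
16 | lithium (4S,6S)-5,5-dimethyl-6-{[(1-phenyl-1H-tetrazol-5-yl)sulfanyl]methyl}-4-(prop-2-en-1-yl)cyclohex-1-en-1-olate (not isolated) | [Li+].C(Sc1nnnn1-c1ccccc1)[C@@H]1C([O-])=CC[C@H](CC=C)C1(C)C | intermediate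
17 | (4S,6S)-5,5-dimethyl-6-{[(1-phenyl-1H-tetrazol-5-yl)sulfanyl]methyl}-4-(prop-2-en-1-yl)cyclohex-1-en-1-yl trifluoromethanesulfonate | C(Sc1nnnn1-c1ccccc1)[C@@H]1C(OS(=O)(=O)C(F)(F)F)=CC[C@H](CC=C)C1(C)C | intermediate
18 | 1-phenyl-5-({[(1R,5S)-2,6,6-trimethyl-5-(prop-2-en-1-yl)cyclohex-2-en-1-yl]methyl}sulfanyl)-1H-tetrazole | C(Sc1nnnn1-c1ccccc1)[C@@H]1C(C)=CC[C@H](CC=C)C1(C)C | intermediate
19 | 1-phenyl-5-({[(1R,5S)-2,6,6-trimethyl-5-(prop-2-en-1-yl)cyclohex-2-en-1-yl]methyl}sulfonyl)-1H-tetrazole | O=S(=O)(C[C@@H]1C(C)=CC[C@H](CC=C)C1(C)C)c1nnnn1-c1ccccc1 | intermediate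
20 | 1-phenyl-5-({[(1R,5S)-2,6,6-trimethyl-5-(3-methylbut-2-en-1-yl)cyclohex-2-en-1-yl]methyl}sulfonyl)-1H-tetrazole | O=S(=O)(C[C@@H]1C(C)=CC[C@H](CC=C(C)C)C1(C)C)c1nnnn1-c1ccccc1 | intermediate
21 | (2E,4E,6E,8E,10E,12E,14E)-2,6,11,15-tetramethylhexadeca-2,4,6,8,10,12,14-heptaenedial (crocetindialdehyde) | O=C/C(C)=C/C=C/C(C)=C/C=C/C=C(C)/C=C/C=C(C)/C=O | starting material
22 | (2S,6R)-2-(3-methylbut-2-en-1-yl)-8'-apo-ε-caroten-8'-al | CC(C)=CC[C@H]1CC=C(C)[C@@H](/C=C/C(C)=C/C=C/C(C)=C/C=C/C=C(C)/C=C/C=C(C)/C=O)C1(C)C | intermediate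
23 | (2S,6R,2'R,6'S)-2'-[(2E)-4-methoxy-3-methyl-4-oxobut-2-en-1-yl]-2-(3-methylbut-2-en-1-yl)-ε,ε-carotene | CC(C)=CC[C@H]1CC=C(C)[C@@H](/C=C/C(C)=C/C=C/C(C)=C/C=C/C=C(C)/C=C/C=C(C)/C=C/[C@H]2C(C)=CC[C@H](C/C=C(\C)C(=O)OC)C2(C)C)C1(C)C | intermediate
24 | (2S,6R,2'R,6'S)-2'-[(2E)-4-hydroxy-3-methylbut-2-en-1-yl]-2-(3-methylbut-2-en-1-yl)-ε,ε-carotene | CC(C)=CC[C@H]1CC=C(C)[C@@H](/C=C/C(C)=C/C=C/C(C)=C/C=C/C=C(C)/C=C/C=C(C)/C=C/[C@H]2C(C)=CC[C@H](C/C=C(\C)CO)C2(C)C)C1(C)C | target

**Step count and risks**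

Total step count: 17. Longest linear sequence: 12 (steps 1–5, 6–10, 16, 17; the ring A branch, steps 1–5, 11–15, 16, 17, is equally long).

Steps most likely to fail:

1. Step 2 (Proposed new method). The enamine may not add to the tetrasubstituted acceptor, 3 may deconjugate under the amine, or the α-centre of 5 may erode before ring closure. The fallback uses only known reactions with auxiliary control. It does not set out from a numbered compound but from commercial 3,3-dimethyl-5-oxohexanoic acid, which takes the place of 3 and 4 and already holds C1'–C6'; it comes back to the route at 8. The ketone is protected (ethylene glycol, TsOH; then LiOH) to give 3,3-dimethyl-4-(2-methyl-1,3-dioxolan-2-yl)butanoic acid F1. Mixed-anhydride coupling (t-BuCOCl, Et3N; lithiated (R)-4-benzyl-1,3-oxazolidin-2-one) gives the imide F2. Evans alkylation (NaN(SiMe3)2, allyl iodide, THF, −78 °C) sets C2' in the allylated imide F3. LiBH4 then gives the primary alcohol F4, and Dess–Martin oxidation the aldehyde F5. Aqueous HCl removes the ketal and KOH/MeOH closes the 1,5-keto aldehyde by aldol condensation to (4S)-5,5-dimethyl-4-(prop-2-en-1-yl)cyclohex-2-en-1-one F6. Kinetic α'-deprotonation (LiN(i-Pr)2, THF, −78 °C) and hydroxymethylation with gaseous formaldehyde give 8.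

2. Step 5. Under Mitsunobu conditions the β-hydroxy ketone may lose formaldehyde by retro-aldol cleavage, or the thiol may add to the ring enone. The fallback sets out from 8 and comes back at 9. Compound 8 is dehydrated on purpose (MsCl, Et3N, CH2Cl2, 0 °C) to the cross-conjugated dienone (4S)-5,5-dimethyl-6-methylidene-4-(prop-2-en-1-yl)cyclohex-2-en-1-one F7. Base-catalysed thia-Michael addition of 1-phenyl-1H-tetrazole-5-thiol (Et3N cat., CH2Cl2) to the exocyclic methylene, the less hindered acceptor terminus, then gives 9; the trans epimer formed beside it is pooled with the product of step 6 as in the main route.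

3. Step 16. The base may deprotonate γ to the enoate of 15, the sulfonyl anion may add to the enoate, or E selectivity may be low. The fallback sets out from 15 and comes back at 24. The ester is reduced first (i-Bu2AlH, CH2Cl2, −78 °C) to (2E)-2-methyl-4-[(1R,5S)-4,6,6-trimethyl-5-{[(1-phenyl-1H-tetrazol-5-yl)sulfonyl]methyl}cyclohex-3-en-1-yl]but-2-en-1-ol F8. Silylation (t-BuMe2SiCl, imidazole) gives its tert-butyldimethylsilyl ether F9. Julia–Kocienski olefination of F9 with 22, followed by the same iodine equilibration, gives the silyl ether of the target F10, and Bu4NF releases 24.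

Further compounds
F1 | step 2 | 3,3-dimethyl-4-(2-methyl-1,3-dioxolan-2-yl)butanoic acid | CC1(CC(C)(C)CC(=O)O)OCCO1
F2 | step 2 | (4R)-4-benzyl-3-[3,3-dimethyl-4-(2-methyl-1,3-dioxolan-2-yl)butanoyl]-1,3-oxazolidin-2-one | CC1(CC(C)(C)CC(=O)N2[C@H](Cc3ccccc3)COC2=O)OCCO1
F3 | step 2 | (4R)-4-benzyl-3-{(2R)-2-[2-methyl-1-(2-methyl-1,3-dioxolan-2-yl)propan-2-yl]pent-4-enoyl}-1,3-oxazolidin-2-one | CC1(CC(C)(C)[C@@H](CC=C)C(=O)N2[C@H](Cc3ccccc3)COC2=O)OCCO1
F4 | step 2 | (2R)-2-[2-methyl-1-(2-methyl-1,3-dioxolan-2-yl)propan-2-yl]pent-4-en-1-ol | CC1(CC(C)(C)[C@@H](CC=C)CO)OCCO1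
F5 | step 2 | (2R)-2-[2-methyl-1-(2-methyl-1,3-dioxolan-2-yl)propan-2-yl]pent-4-enal | CC1(CC(C)(C)[C@@H](CC=C)C=O)OCCO1
F6 | step 2 | (4S)-5,5-dimethyl-4-(prop-2-en-1-yl)cyclohex-2-en-1-one | O=C1C=C[C@H](CC=C)C(C)(C)C1
F7 | step 5 | (4S)-5,5-dimethyl-6-methylidene-4-(prop-2-en-1-yl)cyclohex-2-en-1-one | C=C1C(=O)C=C[C@H](CC=C)C1(C)C
F8 | step 16 | (2E)-2-methyl-4-[(1R,5S)-4,6,6-trimethyl-5-{[(1-phenyl-1H-tetrazol-5-yl)sulfonyl]methyl}cyclohex-3-en-1-yl]but-2-en-1-ol | O=S(=O)(C[C@H]1C(C)=CC[C@H](C/C=C(\C)CO)C1(C)C)c1nnnn1-c1ccccc1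
F9 | step 16 | tert-butyldimethylsilyl ether of F8 | O=S(=O)(C[C@H]1C(C)=CC[C@H](C/C=C(\C)CO[Si](C)(C)C(C)(C)C)C1(C)C)c1nnnn1-c1ccccc1
F10 | step 16 | tert-butyldimethylsilyl ether of 24 | CC(C)=CC[C@H]1CC=C(C)[C@@H](/C=C/C(C)=C/C=C/C(C)=C/C=C/C=C(C)/C=C/C=C(C)/C=C/[C@H]2C(C)=CC[C@H](C/C=C(\C)CO[Si](C)(C)C(C)(C)C)C2(C)C)C1(C)C
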